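## Plan

- Unit 1 is the flavanone whose 2-aryl ring carries the ether oxygen at C4'; unit 2 is the flavanone bonded to that oxygen at C6. The retrosynthesis first cuts the C2–aryl bond of unit 1 (back to 5,7-diacetoxychromone and an arylboronic acid), then the C7–C8 and C4a–C5 bonds in ring A of unit 2.
- Enabling feature: in ring A of unit 2, C6–OAr lies between C5–OH and C7–OH, so C5–C6–C7 is an aryloxymalonyl unit. Its hindered ether bond is made beforehand by SN2 at the sp3 carbon of bromomalonate. C8, C8a and C4a are the methyl carbon, C6 and C5 of a 2-aryl-6-methyl-2,3-dihydropyran-4-one that already holds O1, C2, C3 and C4.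
- Forward order: ring C of unit 2 (aldol, cyclodehydration), ring A of unit 2 (double C-acylation), acetylation, borylation, then arylation of the purchased chromone to complete unit 1, and removal of all five acetates.
- Stereochemistry: C2 of unit 2 (S) comes from the Ti(OiPr)4/(S)-BINOL aldol; C2 of unit 1 (S) comes from catalyst-controlled conjugate arylation with Pd(OCOCF3)2/(R)-t-BuPyOx. No later step uses conditions that open a flavanone.

Key step: step 7

Assumption: (S)-BINOL/Ti(OiPr)4 is taken to direct the dienol ether to the Si face of the aryl aldehyde, and (R)-t-BuPyOx to give the (2S)-flavanone (the opposite of the sense the (S)-ligand shows with cyclic enones); if a model run shows the reverse, the other ligand enantiomer is used.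

## Route

Step 1
Reactants: 1 acetylacetone
Product: 2 2,4-bis(trimethylsilyloxy)penta-1,3-diene
Conditions: TMSOTf (2.2 equiv), Et3N (2.5 equiv), Et2O, 0 °C to rt; ether layer separated and distilled
Reagents that add atoms: trimethylsilyl trifluoromethanesulfonate, C[Si](C)(C)OS(=O)(=O)C(F)(F)F
Why: Double soft enolisation and O-silylation of a 1,3-diketone with a silyl triflate and an amine, the usual entry to 1,3-bis(silyl enol ethers).

Step 2
Reactants: 3 4-acetoxybenzaldehyde; 2 2,4-bis(trimethylsilyloxy)penta-1,3-diene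
Product: 5 (S)-2-(4-acetoxyphenyl)-6-methyl-2,3-dihydro-4H-pyran-4-one, via hydroxy diketone 4 (not isolated)
Conditions: Ti(OiPr)4 (10 mol%), (S)-BINOL (10 mol%), THF, −78 °C to rt; then TFA, CH2Cl2, 0 °C to rt
Reagents that add atoms: none
Why: Catalytic asymmetric Mukaiyama-type aldol addition of the diene terminus to the aldehyde held on the chiral titanium BINOLate (Si-face attack sets the S carbinol), after which TFA removes the silyl groups and closes the δ-hydroxy-β-diketone by 6-exo-trig hemiketalisation and dehydration without touching the carbinol C–O bond.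

Step 3
Reactants: 5 (S)-2-(4-acetoxyphenyl)-6-methyl-2,3-dihydro-4H-pyran-4-one
Product: 6 (S)-2-(4-acetoxyphenyl)-4-(tert-butyldimethylsilyloxy)-6-methylene-3,6-dihydro-2H-pyran
Conditions: TBSOTf (1.2 equiv), i-Pr2NEt (1.5 equiv), CH2Cl2, −78 °C; pentane, filtration, evaporation, used at once
Reagents that add atoms: tert-butyldimethylsilyl trifluoromethanesulfonate, CC(C)(C)[Si](C)(C)OS(=O)(=O)C(F)(F)F
Why: Soft enolisation of a vinylogous ester: O-silylation gives a 4-silyloxy-dihydropyrylium ion whose charge rests mainly on O1=C6 (alkoxy is the better donor), so the hindered amine should take a proton from the exposed 6-methyl group rather than from C3 next to the aryl-bearing carbon, and no amide or alkoxide base is present to open the ring.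

Step 4
Reactants: 7 4-bromophenol; 8 diethyl bromomalonate
Product: 9 diethyl 2-(4-bromophenoxy)malonate
Conditions: K2CO3, acetone, reflux
Reagents that add atoms: none
Why: Williamson-type SN2 displacement of bromide at the doubly activated sp3 carbon by the phenoxide, which forms the later hindered C6–O–aryl bond before any ortho substituent exists.

Step 5
Reactants: 9 diethyl 2-(4-bromophenoxy)malonate
Product: 10 2-(4-bromophenoxy)malonic acid
Conditions: KOH (2.5 equiv), EtOH/H2O, 0 °C to rt; then cold 2 M HCl to pH 1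
Reagents that add atoms: potassium hydroxide, [K+].[OH-]
Why: Ester saponification, with cold acidification to keep the aryloxymalonic acid from decarboxylating.

Step 6
Reactants: 10 2-(4-bromophenoxy)malonic acid
Product: 11 2-(4-bromophenoxy)malonyl dichloride
Conditions: (COCl)2 (3 equiv), DMF (cat.), CH2Cl2, 0 °C to rt; evaporated, used crude
Reagents that add atoms: oxalyl chloride, O=C(Cl)C(Cl)=O
Why: Acid chloride formation through the chloroiminium species from DMF and oxalyl chloride under mild, base-free conditions.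

Step 7
Reactants: 6 (S)-2-(4-acetoxyphenyl)-4-(tert-butyldimethylsilyloxy)-6-methylene-3,6-dihydro-2H-pyran; 11 2-(4-bromophenoxy)malonyl dichloride
Product: 14 (S)-4'-O-acetyl-6-(4-bromophenoxy)-5,7-dihydroxyflavanone, via keto acid chloride 12 (not isolated), via acylketene 13 (not isolated)
Conditions: 6 added slowly to 11 (1.1 equiv), CH2Cl2 (0.05 M), −78 °C to rt, then 40 °C; pH 5 buffer work-up
Reagents that add atoms: none
Why: Proposed new method: the exocyclic CH2 of 6, the terminus of a 1-alkoxy-3-silyloxy diene, attacks one acid chloride of 11 in a vinylogous Mukaiyama-type acylation and chloride removes the silyl group, returning the dihydropyranone as 12 (C7–C8 bond); the remaining α-aryloxy-β-keto acid chloride then loses HCl to acylketene 13, whose enol form is a dienylketene that closes onto the ring α-carbon (C4a–C5 bond) and enolises to the 5,7-dihydroxy arene. The closest known reactions are the [3+3] cyclocondensations of 1,3-bis(silyl enol ethers) with 1,3-dielectrophiles (2-aryloxy ones included) to phenols, the C,C-diacylation of enol ethers by malonyl dichloride (Effenberger cyclisation) and the benzannulation of dienylketenes. Ring A of unit 2 closes by 6π-electrocyclisation of the dienylketene, equivalent to a 6-(enolendo)-exo C-acylation; every other intramolecular acylation site would need a four- or eight-membered ring. No stereocentre is formed, and C2 should stay intact because no base is present and the 4-acetoxyphenyl group disfavours benzylic ionisation by the HCl released. The step needs C- over O-acylation and ring closure over oligomerisation: the methylene activated by both oxygens is the most nucleophilic site of 6, and slow addition of 6 to the dichloride at low temperature and moderate dilution should keep one malonyl unit per diene. Because the dielectrophile is symmetric and O1 and C2 are already in place, no 6- versus 8-aryloxy question arises.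

Step 8
Reactants: 14 (S)-4'-O-acetyl-6-(4-bromophenoxy)-5,7-dihydroxyflavanone
Product: 15 (S)-4',5,7-tri-O-acetyl-6-(4-bromophenoxy)flavanone
Conditions: Ac2O (4 equiv), pyridine, DMAP (cat.), CH2Cl2, 0 °C to rt
Reagents that add atoms: acetic anhydride, CC(=O)OC(C)=O
Why: DMAP-catalysed O-acylation of both phenols, which masks them against periodate in step 10 and against phenoxide-induced ring opening, under a base too weak to deprotonate C3.

Step 9
Reactants: 15 (S)-4',5,7-tri-O-acetyl-6-(4-bromophenoxy)flavanone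
Product: 16 (S)-4',5,7-tri-O-acetyl-6-[4-(4,4,5,5-tetramethyl-1,3,2-dioxaborolan-2-yl)phenoxy]flavanone
Conditions: B2pin2 (1.5 equiv), Pd(dppf)Cl2 (5 mol%), KOAc (3 equiv), 1,4-dioxane, 85 °C
Reagents that add atoms: bis(pinacolato)diboron, CC1(C)OB(OC1(C)C)B1OC(C)(C)C(C)(C)O1
Why: Miyaura borylation (insertion of zerovalent palladium into the C–Br bond, acetate-assisted transmetalation with the diboron, reductive elimination), with KOAc in dry dioxane too weak to open the flavanone or cleave aryl acetates.

Step 10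
Reactants: 16 (S)-4',5,7-tri-O-acetyl-6-[4-(4,4,5,5-tetramethyl-1,3,2-dioxaborolan-2-yl)phenoxy]flavanone
Product: 17 {4-[((S)-4',5,7-triacetoxyflavanon-6-yl)oxy]phenyl}boronic acid
Conditions: NaIO4 (3 equiv), THF/H2O (4:1), rt; then 1 M HCl, rt
Reagents that add atoms: water, O
Why: Periodate cleaves the pinacol released on hydrolysis to acetone and so pulls the boronic ester to the free boronic acid under mildly acidic conditions that aryl acetates and the flavanone tolerate.

Step 11
Reactants: 18 5,7-dihydroxychromone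
Product: 19 5,7-diacetoxychromone
Conditions: Ac2O, pyridine, DMAP (cat.), rt
Reagents that add atoms: acetic anhydride, CC(=O)OC(C)=O
Why: Standard phenol acylation; the acetates also make the chromone a better Michael acceptor than ethers or free phenols would.

Step 12
Reactants: 17 {4-[((S)-4',5,7-triacetoxyflavanon-6-yl)oxy]phenyl}boronic acid; 19 5,7-diacetoxychromone
Product: 20 penta-O-acetyl derivative of the target
Conditions: Pd(OCOCF3)2 (10 mol%), (R)-t-BuPyOx (12 mol%), NH4PF6 (30 mol%), H2O (5 equiv), 19 (2 equiv), ClCH2CH2Cl, 60 °C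
Reagents that add atoms: none
Why: Asymmetric conjugate addition of an arylboronic acid to a chromone catalysed by a cationic divalent palladium pyridine-oxazoline complex (transmetalation, face-selective insertion of C2=C3, protonolysis of the palladium enolate); the tert-butyl group of the (R)-ligand should set C2 of unit 1 as S under catalyst control, and the neutral medium leaves C2 of unit 2 and the acetates alone.

Step 13
Reactants: 20 penta-O-acetyl derivative of the target
Product: 21 CNP0184214.1
Conditions: HCl (3 M in MeOH), THF, 40 °C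
Reagents that add atoms: none
Why: Acid-catalysed transesterification of the five aryl acetates to methyl acetate; acid, unlike base, does not open flavanones to chalcones, so both C2 centres should be kept.

## Compound list

1 | acetylacetone | CC(=O)CC(C)=O | starting material
2 | 2,4-bis(trimethylsilyloxy)penta-1,3-diene (geometric mixture as obtained) | C=C(O[Si](C)(C)C)C=C(C)O[Si](C)(C)C | intermediate
3 | 4-acetoxybenzaldehyde | CC(=O)Oc1ccc(C=O)cc1 | starting material
4 | (S)-6-(4-acetoxyphenyl)-6-hydroxyhexane-2,4-dione (aldol adduct after loss of its silyl groups) | CC(=O)CC(=O)C[C@H](O)c1ccc(OC(C)=O)cc1 | intermediate (not isolated)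
5 | (S)-2-(4-acetoxyphenyl)-6-methyl-2,3-dihydro-4H-pyran-4-one | CC1=CC(=O)C[C@@H](c2ccc(OC(C)=O)cc2)O1 | intermediate
6 | (S)-2-(4-acetoxyphenyl)-4-(tert-butyldimethylsilyloxy)-6-methylene-3,6-dihydro-2H-pyran | C=C1C=C(O[Si](C)(C)C(C)(C)C)C[C@@H](c2ccc(OC(C)=O)cc2)O1 | intermediate
7 | 4-bromophenol | Oc1ccc(Br)cc1 | starting material
8 | diethyl bromomalonate | CCOC(=O)C(Br)C(=O)OCC | starting material
9 | diethyl 2-(4-bromophenoxy)malonate | CCOC(=O)C(Oc1ccc(Br)cc1)C(=O)OCC | intermediate
10 | 2-(4-bromophenoxy)malonic acid | OC(=O)C(Oc1ccc(Br)cc1)C(O)=O | intermediate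
11 | 2-(4-bromophenoxy)malonyl dichloride | O=C(Cl)C(Oc1ccc(Br)cc1)C(Cl)=O | intermediate
12 | (2S)-2-(4-acetoxyphenyl)-6-[3-(4-bromophenoxy)-4-chloro-2,4-dioxobutyl]-2,3-dihydro-4H-pyran-4-one (epimers at the side-chain CH) | O=C(Cl)C(Oc1ccc(Br)cc1)C(=O)CC1=CC(=O)C[C@@H](c2ccc(OC(C)=O)cc2)O1 | intermediate (not isolated)
13 | (S)-2-(4-acetoxyphenyl)-6-[3-(4-bromophenoxy)-2,4-dioxobut-3-en-1-yl]-2,3-dihydro-4H-pyran-4-one (acylketene) | O=C=C(Oc1ccc(Br)cc1)C(=O)CC1=CC(=O)C[C@@H](c2ccc(OC(C)=O)cc2)O1 | intermediate (not isolated)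
14 | (S)-4'-O-acetyl-6-(4-bromophenoxy)-5,7-dihydroxyflavanone | O=C1C[C@@H](c2ccc(OC(C)=O)cc2)Oc2cc(O)c(Oc3ccc(Br)cc3)c(O)c21 | intermediate
15 | (S)-4',5,7-tri-O-acetyl-6-(4-bromophenoxy)flavanone | O=C1C[C@@H](c2ccc(OC(C)=O)cc2)Oc2cc(OC(C)=O)c(Oc3ccc(Br)cc3)c(OC(C)=O)c21 | intermediate
16 | (S)-4',5,7-tri-O-acetyl-6-[4-(4,4,5,5-tetramethyl-1,3,2-dioxaborolan-2-yl)phenoxy]flavanone | O=C1C[C@@H](c2ccc(OC(C)=O)cc2)Oc2cc(OC(C)=O)c(Oc3ccc(B4OC(C)(C)C(C)(C)O4)cc3)c(OC(C)=O)c21 | intermediate
17 | {4-[((S)-4',5,7-triacetoxyflavanon-6-yl)oxy]phenyl}boronic acid | O=C1C[C@@H](c2ccc(OC(C)=O)cc2)Oc2cc(OC(C)=O)c(Oc3ccc(B(O)O)cc3)c(OC(C)=O)c21 | intermediate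
18 | 5,7-dihydroxychromone | O=c1ccoc2cc(O)cc(O)c12 | starting material
19 | 5,7-diacetoxychromone | CC(=O)Oc1cc(OC(C)=O)c2c(=O)ccoc2c1 | intermediate
20 | (2S)-2-{4-[((2S)-5,7-diacetoxy-2-(4-acetoxyphenyl)-4-oxochroman-6-yl)oxy]phenyl}-4-oxochroman-5,7-diyl diacetate | O=C1C[C@@H](c2ccc(Oc3c(OC(C)=O)cc4c(c3OC(C)=O)C(=O)C[C@@H](c3ccc(OC(C)=O)cc3)O4)cc2)Oc2cc(OC(C)=O)cc(OC(C)=O)c21 | intermediate
21 | (2S)-5,7-dihydroxy-2-{4-[((2S)-5,7-dihydroxy-2-(4-hydroxyphenyl)-4-oxochroman-6-yl)oxy]phenyl}chroman-4-one (CNP0184214.1) | O=C1C[C@@H](c2ccc(Oc3c(O)cc4c(c3O)C(=O)C[C@@H](c3ccc(O)cc3)O4)cc2)Oc2cc(O)cc(O)c21 | target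

## Step count and risks

Total steps: 13. Longest linear sequence: 9 steps (steps 1, 2, 3, 7, 8, 9, 10, 12, 13; the malonyl branch through steps 4, 5, 6 is equally long).

Steps most likely to fail:

1. Step 7 (new method). What may go wrong: O-acylation of the dienol ether or of the enolised mono-adduct in place of C-acylation; reaction of 12 or 13 with a second diene before ring closure, giving oligomers; or protodesilylation of 6 by the HCl released. Fallback, with known reactions only: ring A of unit 2 is taken from a benzene ring and the ether is made by phenol arylation. This fallback sets out from purchased xanthoxylin (2'-hydroxy-4',6'-dimethoxyacetophenone) rather than from a numbered compound, uses none of 1–14, and comes back to the route at 15. Elbs persulfate oxidation (K2S2O8, aqueous NaOH, then acid hydrolysis of the aryl sulfate) hydroxylates para to the phenol to give 2',5'-dihydroxy-4',6'-dimethoxyacetophenone F1. As its dianion (t-BuOK, THF) this is arylated at the non-chelated, more nucleophilic 5'-oxygen with bis(4-bromophenyl)iodonium triflate, a metal-free method that tolerates di-ortho-substituted phenols, giving 5'-(4-bromophenoxy)-2'-hydroxy-4',6'-dimethoxyacetophenone F2. DMF dimethyl acetal gives the enaminone (E)-1-[5-(4-bromophenoxy)-2-hydroxy-4,6-dimethoxyphenyl]-3-(dimethylamino)prop-2-en-1-one F3, which HCl closes to 6-(4-bromophenoxy)-5,7-dimethoxychromone F4; the para relation between the ring-forming hydroxyl and the aryloxy group fixes the 6-position. BBr3 in CH2Cl2 gives 6-(4-bromophenoxy)-5,7-dihydroxychromone F5, and Ac2O/pyridine gives 5,7-diacetoxy-6-(4-bromophenoxy)chromone F6. Conjugate addition of purchased 4-acetoxyphenylboronic acid to F6 under the conditions of step 12 (Pd(OCOCF3)2, (R)-t-BuPyOx) gives 15.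

2. Step 3. What may go wrong: proton loss from C3 in place of the methyl group, leading to the endocyclic 2H-pyran silyl ether, which can ring-open electrocyclically and erase C2; 6 may also be protodesilylated during isolation. Fallback: move to the pyranone oxidation level, where only the methyl protons are available, and set C2 afterwards. It sets out from 5 and comes back at 15. DDQ in dioxane at 90 °C dehydrogenates 5 to 2-(4-acetoxyphenyl)-6-methyl-4H-pyran-4-one F7. TBSOTf/Et3N gives 6-(4-acetoxyphenyl)-4-(tert-butyldimethylsilyloxy)-2-methylene-2H-pyran F8. Reaction with 11 as in step 7 gives 4'-O-acetyl-6-(4-bromophenoxy)-5,7-dihydroxyflavone F9, and acetylation as in step 8 gives 4',5,7-tri-O-acetyl-6-(4-bromophenoxy)flavone F10. Asymmetric conjugate reduction of the C2=C3 bond with a chiral copper hydride catalyst (Cu(OAc)2, the DTBM-SEGPHOS enantiomer that gives the S product, (EtO)2MeSiH, t-BuOH, toluene), which tolerates the aryl bromide, gives 15.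

3. Step 12. What may go wrong: slow transmetalation and protodeboronation of the bulky, electron-rich boronic acid; partial acetate hydrolysis in the wet medium at 60 °C; or incomplete catalyst control. Fallback: reverse the order, so that unit 1 is made first with a simple boronic acid and carried on the malonyl unit into the ring-forming step. It sets out from 19 and comes back at 21. Conjugate addition of purchased 4-hydroxyphenylboronic acid to 19 under the conditions of step 12 gives (S)-5,7-diacetoxy-4'-hydroxyflavanone F11. Rh2(OAc)4-catalysed O–H insertion of di-tert-butyl diazomalonate (CH2Cl2, reflux, no base) gives di-tert-butyl 2-{4-[(S)-5,7-diacetoxy-4-oxochroman-2-yl]phenoxy}malonate F12. TFA in CH2Cl2 gives 2-{4-[(S)-5,7-diacetoxy-4-oxochroman-2-yl]phenoxy}malonic acid F13, and oxalyl chloride with catalytic DMF gives 2-{4-[(S)-5,7-diacetoxy-4-oxochroman-2-yl]phenoxy}malonyl dichloride F14. Reaction of F14 with 6 as in step 7 gives the 4''',5,7-tri-O-acetyl derivative of the target F15, and methanolic HCl as in step 13 gives 21.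

## Further compounds

F1 | step 7 | 2',5'-dihydroxy-4',6'-dimethoxyacetophenone | CC(=O)c1c(O)cc(OC)c(O)c1OC
F2 | step 7 | 5'-(4-bromophenoxy)-2'-hydroxy-4',6'-dimethoxyacetophenone | CC(=O)c1c(O)cc(OC)c(Oc2ccc(Br)cc2)c1OC
F3 | step 7 | (E)-1-[5-(4-bromophenoxy)-2-hydroxy-4,6-dimethoxyphenyl]-3-(dimethylamino)prop-2-en-1-one | CN(C)/C=C/C(=O)c1c(O)cc(OC)c(Oc2ccc(Br)cc2)c1OC
F4 | step 7 | 6-(4-bromophenoxy)-5,7-dimethoxychromone | COc1cc2occc(=O)c2c(OC)c1Oc1ccc(Br)cc1
F5 | step 7 | 6-(4-bromophenoxy)-5,7-dihydroxychromone | O=c1ccoc2cc(O)c(Oc3ccc(Br)cc3)c(O)c12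
F6 | step 7 | 5,7-diacetoxy-6-(4-bromophenoxy)chromone | CC(=O)Oc1cc2occc(=O)c2c(OC(C)=O)c1Oc1ccc(Br)cc1
F7 | step 3 | 2-(4-acetoxyphenyl)-6-methyl-4H-pyran-4-one | Cc1cc(=O)cc(-c2ccc(OC(C)=O)cc2)o1
F8 | step 3 | 6-(4-acetoxyphenyl)-4-(tert-butyldimethylsilyloxy)-2-methylene-2H-pyran | C=C1C=C(O[Si](C)(C)C(C)(C)C)C=C(c2ccc(OC(C)=O)cc2)O1
F9 | step 3 | 4'-O-acetyl-6-(4-bromophenoxy)-5,7-dihydroxyflavone | O=c1cc(-c2ccc(OC(C)=O)cc2)oc2cc(O)c(Oc3ccc(Br)cc3)c(O)c12
F10 | step 3 | 4',5,7-tri-O-acetyl-6-(4-bromophenoxy)flavone | O=c1cc(-c2ccc(OC(C)=O)cc2)oc2cc(OC(C)=O)c(Oc3ccc(Br)cc3)c(OC(C)=O)c12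
F11 | step 12 | (S)-5,7-diacetoxy-4'-hydroxyflavanone | O=C1C[C@@H](c2ccc(O)cc2)Oc2cc(OC(C)=O)cc(OC(C)=O)c21
F12 | step 12 | di-tert-butyl 2-{4-[(S)-5,7-diacetoxy-4-oxochroman-2-yl]phenoxy}malonate | CC(C)(C)OC(=O)C(Oc1ccc(cc1)[C@@H]1CC(=O)c2c(OC(C)=O)cc(OC(C)=O)cc2O1)C(=O)OC(C)(C)C
F13 | step 12 | 2-{4-[(S)-5,7-diacetoxy-4-oxochroman-2-yl]phenoxy}malonic acid | OC(=O)C(Oc1ccc(cc1)[C@@H]1CC(=O)c2c(OC(C)=O)cc(OC(C)=O)cc2O1)C(O)=O
F14 | step 12 | 2-{4-[(S)-5,7-diacetoxy-4-oxochroman-2-yl]phenoxy}malonyl dichloride | O=C(Cl)C(Oc1ccc(cc1)[C@@H]1CC(=O)c2c(OC(C)=O)cc(OC(C)=O)cc2O1)C(Cl)=O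
F15 | step 12 | (2S)-2-{4-[((2S)-2-(4-acetoxyphenyl)-5,7-dihydroxy-4-oxochroman-6-yl)oxy]phenyl}-4-oxochroman-5,7-diyl diacetate | O=C1C[C@@H](c2ccc(Oc3c(O)cc4c(c3O)C(=O)C[C@@H](c3ccc(OC(C)=O)cc3)O4)cc2)Oc2cc(OC(C)=O)cc(OC(C)=O)c21
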